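The readings are simulated with constants of no real substance; scatter was added.

**Wrong ruler.** Time on the bench is the wrong ruler for Wednesday's flask, which is the flask asked about and is still running. Use the catalyst clock instead: [catalyst], which is loading times [substrate] at the start, multiplied by the time run. At 3.0 h this flask stands at 29.9 mM·min.

| flask | substrate | gas phase | catalyst | remark | time |
|---|---|---|---|---|---|
| Wednesday's | 0.20 M | 6.7 mM (held) | 0.083 mol% | the very flask that is asked about, followed so far |  |
| Sunday's | 0.30 M | 6.7 mM (held) | 0.083 mol% | run made earlier |  |
| flask | 0.20 M | 6.7 mM (held) | 0.083 mol% |  | 3.0 h |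

| run | time / min | target / % |
|---|---|---|
| Wednesday's | 12.0 | 5.7 |
| Wednesday's | 25.0 | 9.3 |
| Wednesday's | 40.0 | 10.4 |
| Wednesday's | 50.0 | 10.7 |
| Wednesday's | 60.0 | 10.6 |
| Wednesday's | 80.0 | 9.6 |
| Sunday's | 20.0 | 9.1 |
| Sunday's | 40.0 | 10.7 |
| Sunday's | 60.0 | 9.4 |
| Sunday's | 80.0 | 7.1 |
| Sunday's | 120 | 5.1 |

(scatter of a reading: 0.3 percentage points)

- at the start none of the gas is dissolved
- reactions considered so far: gas phase <-> dissolved gas; substrate + dissolved gas + catalyst -> catalyst + target; catalyst + target -> catalyst + over-reaction product

- maple: doubling the amount of catalyst, all else as stated
- alder: doubling the saturation concentration of gas phase, all else as stated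
- birch: doubling the transfer coefficient of the gas phase, all else as stated

- how much target there is at 3.0 h, in percent of the substrate charged
- concentration of dissolved gas in solution at 50 min, in percent of saturation
- the change that raises the amount of target at 3.0 h, in percent of the substrate charged most ("none" if none brings more than 2 percentage points) (maple / alder / birch / none)
- amount of target at 3.0 h, in percent of the substrate charged, after alder

**Main step.** Take first substrate + dissolved gas + catalyst → target, with [dissolved gas] held. Substrate then decays in a pseudo-first-order way along the clock, and target can just climb. Wednesday's flask does climb, to 5.7 % at 12.0 min.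

**Second step.** Add catalyst + target → over-reaction product. It runs on the same clock, so with [dissolved gas] held, percent target depends on the clock and on nothing else in the charge. Now the number turns: Wednesday's flask reads 10.7 % at 50.0 min, then 9.6 % at 80.0 min.

**Gas transfer.** A lagging transfer shows up as the flask with more [catalyst] falling behind on the clock. Wednesday's flask at 60.0 min and Sunday's run at 40.0 min both stand at 9.96 mM·min. They read 10.6 % and 10.7 %, a difference of 0.1 percentage points, with a scatter of 0.3 points. So I take [dissolved gas] as staying near 6.7 mM.

**My reckoning.** Sunday's last reading, at 120 min, stands at 29.9 mM·min, the clock of the flask at 3.0 h. So I expect 5.1 % of target. Maple moves the flask further along the clock, and Sunday's readings fall along it from 10.7 % to 5.1 %, so I expect less target. I expect birch to leave [dissolved gas] near where it stands. Alder changes [dissolved gas], which the clock rule holds, so no run speaks for it. I expect no gain above 2 points from it, and I choose none.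

**The forecast.** It says 5.7 % of target at 3.0 h, 70 % of saturation at 50 min on the ground that “Early rates suggest mild gas limitation”, none as the best change, and 3.8 % of target after alder. Its saturation differs from mine.

**The flask.** The flask gives 5.20 % of target at 3.0 h and 99.6 % of saturation at 50 min, the second above the forecast by 30 points. The choice is none: maple −3.6 points, alder −1.5 points, birch 0 points, and alder leaves 3.75 % of target at 3.0 h.

    gas phase ⇌ dissolved gas, rate k1*(csat - [dissolved gas]) (kL = 34.9 min⁻¹)
    substrate + dissolved gas + catalyst → catalyst + target (k = 6060 M⁻² min⁻¹)
    catalyst + target → catalyst + over-reaction product (k = 273 M⁻¹ min⁻¹)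

**The neighbour.** With 0.033 mol% of catalyst, the same flask reaches 11.9 mM·min at 3.0 h, against 29.9 mM·min for the flask itself. That is where Wednesday's flask stood at 71.6 min, between its readings at 60.0 min and 80.0 min, whose mean is 10.1 %. The neighbour gives 10.1 % of target, with 62 % of the substrate left.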